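The runs were computed on assumed constants, and the scatter is random.

The target did not last in the autumn run: with reagent at 2.3 M and substrate down to 0.2%, it fell from 39.6% at 12.0 s to 6.8% at 40.0 s. You asked for a quick number, and your hunch was that too much reagent costs target, so here is how I would count it.

the same everywhere: substrate 0.047 M
- spring: reagent 0.075 M; run made earlier
- autumn: reagent 2.3 M; run made earlier
- Thursday's: reagent 0.0600 M; time 2.0 min
- Wednesday's: reagent 0.200 M; time 2.0 min
- Friday's: reagent 0.600 M; time 2.0 min
- Monday's: reagent 1.50 M; time 2.0 min

| run | time / s | target / % | substrate / % |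
|---|---|---|---|
| spring | 15.0 | 15.5 | 80.8 |
| spring | 30.0 | 25.3 | 66.0 |
| spring | 50.0 | 34.9 | 52.2 |
| spring | 60.0 | 37.6 | 46.9 |
| spring | 80.0 | 43.3 | 39.3 |
| autumn | 10.0 | 45.5 | 1.1 |
| autumn | 12.0 | 39.6 | 0.2 |
| autumn | 25.0 | 17.8 | 0 |
| autumn | 40.0 | 6.8 | 0.2 |
| autumn | 80.0 | 0.5 | 0 |

(scatter of a reading: 0.5 percentage points)

1. [target] at the end for Thursday's, Wednesday's, Friday's, Monday's, in this order
2. how the row runs (rises all the way / falls, then rises / hardly changes / rises, then falls / falls all the way)

- "hardly changes" means that all values lie within two and a half points (for a concentration: within two and a half percent of the largest)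

Reagent stands far above substrate in the autumn run, so the decay there is pseudo-first-order. If it goes with the first power of reagent, those readings give a rate constant k_T of 0.0274 /M/s. At its charged reagent, Monday's has a target half-life of 16.9 s: this half-life h is ln 2 divided by k_T and by the reagent concentration, and you count how many such half-lives fit into the run. At its charged reagent, Thursday's has a half-life of 422 s, so 0.284 of them fit into 2.0 min, while Monday's fits 7.10. Spring's substrate still stood at 39.3% after 80.0 s; that run had more reagent than Thursday's but a shorter time, so I expect Thursday's to be short of conversion, not of survival. My quick number for Monday's takes the whole charge as target from the start and halves it that many times, which leaves 3.41 × 10⁻⁴ M.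

The forecast gives 0.0208 M, 0.0238 M, 0.0068 M and 3.000 × 10⁻⁴ M, so its row rises, then falls, and it says “The row rises slightly, then falls sharply”. For Monday's, its number is below mine.

The flasks give 0.0210 M, 0.0232 M, 0.00631 M and 2.78 × 10⁻⁴ M, so the row rises, then falls.

    substrate + reagent → target (k = 0.159 /M/s)
    substrate + reagent → isomer of the product (k = 0.0486 /M/s)
    reagent + target → over-reaction product (k = 0.0293 /M/s)

On Monday's substrate stands at 0% after 1.00 min, and with reagent at 94.5% of its charge at the end h becomes 17.9 s, which takes the target from 7.16% to 0.701% over the second minute, where the flask shows 0.592%. On Friday's, with substrate at 0.107% after 1.00 min and reagent at 87.2% of its charge at the end, h is 48.4 s, which takes the target from 33.8% to 14.3% over the second minute, and the flask shows 13.4%.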